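The numbers were chosen freely; the result is computed.

I cannot integrate this flask by hand, so I fence its answers between a high estimate and a low bound.

    electrophile + nucleophile → acid set free + target (k1 = 0.023 L mol⁻¹ h⁻¹)
    nucleophile + acid set free ⇌ protonated nucleophile, settled at all times (K2 = 160 L mol⁻¹)
    target ⇌ isomer of the product (K3 = 23, k3 = 0.0083 h⁻¹)
    nucleophile ⇌ dormant form (K4 = 4.0, k4 = 0.12 h⁻¹)
    electrophile + protic impurity → quenched substrate (k5 = 0.19 L mol⁻¹ h⁻¹)

electrophile 0.42 M; nucleophile 1.26 M; protic impurity 0.210 M; time 10 d

1. part of the electrophile that has reacted at 10 d
2. share of free nucleophile in free nucleophile and protonated nucleophile together, at 10 d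

**The exposure.** The impurity's half-life on the electrophile, at charged concentrations, is 0.72 d, short against 10 d, so I let it take its whole charge at once, leaving 0.210 M of electrophile to a pseudo-first-order decay by step 1. That decay is counted by the exposure, k1 times the time integral of free [nucleophile]. Step 4 relaxes in 0.193 d to [nucleophile] = 0.252 M, and the excess before that balance is worth 1.11 d of extra time at this level.

**High estimate.** If acid costs no nucleophile, the exposure is 1.55, and c comes to about 89.3%. This is an estimate and no ceiling, for the impurity taking its charge at once is a simplification that lowers c: the electrophile's half-life as charged is 1.0 d by step 1 alone, beside 0.72 d by step 5 alone.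

**Lower bound.** Each acid costs two nucleophiles, one in the target and one protonated. If step 1 turns over the whole remainder, [nucleophile] ends at 0.168 M. Taking that level for the run gives exposure 1.08 and c above 83.1%.

**Going round.** Putting the acid this implies, 0.139 M, back in gives exposure 1.24. That gives acid 0.149 M and [nucleophile] 0.192 M, and a second round gives 1.22. I commit to c = 85.2%. Since nearly all of the acid is bound, fr = 57.1%.

**The forecast.** It gives 89% (85% to 93%) and 54% (50% to 58%), adding that “the product isomerisation affects neither answer”. Its c lies inside my bracket, higher than my value.

**The result.** The simulation gives 89.1% and 53.5%, which puts c close to my high estimate, and 0.79% of the impurity's charge remains. In the neighbour flask with 0.32 M of nucleophile, 0.0213% of the impurity's charge remains. The high-estimate exposure scales with the charge to 0.393, which gives c = 66.2%, and that neighbour's simulated c is 64.6%.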